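**Plan**

- Retrosynthetic cuts, in order: the C2–O ester bond; C12–C13 and C11–C12 (two boron homologations); C9–C11 (methylenation of a C9 ketone); one C4 methyl (hydromethylation of C4=CH2); C2–C3 (ring A, carbonyl-ene); C10–C1 and C10–CH3 (enolate alkylations).
- Forward: (S)-carvone is ring B; C10 is made quaternary by methylation, then acetate alkylation; the derived keto aldehyde closes ring A; the C4 gem-dimethyl, the C9 methylene, the C11–C13 chain and the senecioate follow.
- Enabling feature: ring B of the target (C5–C10, with the C8 methyl, the C7=C8 alkene and the C5 stereocentre) is carvone itself. Its isopropenyl carbon is C4, the CH2 terminus is C3 and the methyl is one of the C4 methyls, so a C1–C2 aldehyde arm on C10 sets up a type 2 carbonyl-ene closure of ring A that places oxygen at C2.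
- Stereochemistry: C5 from carvone; C10 by alkylation anti to isopropenyl; C2 by the closed ene transition state (axial carbinol) followed by Mitsunobu inversion; C9 by hydroboration anti to the C10 methyl; C13 from (R)-but-3-en-2-ol by stereospecific lithiation–borylation.

Key step: step 5

Remark: labdane numbering is used for every bicyclic compound, and syn or anti always refers to the face of the angular C10 methyl group.

**Route**

Step 1
Reactants: 1 (S)-(+)-carvone
Product: 3 (5S)-6-methylcarvone as a mixture of C6 epimers, via carvone lithium dienolate 2 (not isolated)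
Conditions: LiN(iPr)2, THF, −78 °C; MeI, −78 → 0 °C
Reagents that add atoms: iodomethane CI
Why: Kinetic deprotonation on the CH2 side of the enone gives the cross-conjugated dienolate, and its SN2 methylation (enolate alkylation) installs the future C10 methyl; the configuration of this carbon is irrelevant because it is enolised again in step 2.

Step 2
Reactants: 3 (5S)-6-methylcarvone, 4 ethyl bromoacetate
Product: 6 ethyl 2-[(1R,6R)-1,3-dimethyl-2-oxo-6-(prop-1-en-2-yl)cyclohex-3-en-1-yl]acetate, via 6-methylcarvone lithium dienolate 5 (not isolated)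
Conditions: LiN(iPr)2, THF, −78 → 0 °C; 4, DMPU, −78 °C → rt
Reagents that add atoms: none
Why: Enolate alkylation of the tetrasubstituted dienolate takes place on the face anti to the neighbouring isopropenyl group, which sits pseudoaxial to avoid allylic strain with the enolate methyl, so the new quaternary C10 carries CH2CO2Et trans and CH3 cis to isopropenyl.

Step 3
Reactants: 6 keto ester
Product: 7 (5R,6R)-6-(2-hydroxyethyl)-2,6-dimethyl-5-(prop-1-en-2-yl)cyclohex-2-en-1-ol as a mixture of carbinol epimers
Conditions: LiAlH4, Et2O, 0 °C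
Reagents that add atoms: none
Why: Hydride reduction with LiAlH4 reduces the hindered enone in the 1,2-sense and the ester completely, giving a 1,4-diol whose carbinol configuration is erased again in step 4.

Step 4
Reactants: 7 diol
Product: 8 2-[(1R,6R)-1,3-dimethyl-2-oxo-6-(prop-1-en-2-yl)cyclohex-3-en-1-yl]acetaldehyde
Conditions: (COCl)2, DMSO, CH2Cl2, −78 °C; Et3N, −78 → 0 °C
Reagents that add atoms: none
Why: Swern oxidation converts both hydroxyls into alkoxysulfonium salts before base is added, so the allylic and the primary alcohol are oxidised together and the 1,4-diol cannot pass through a lactol to a lactone.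

Step 5
Reactants: 8 keto aldehyde
Product: 10 (4aR,7S,8aR)-7-hydroxy-2,8a-dimethyl-5-methylidene-4a,5,6,7,8,8a-hexahydronaphthalen-1(4H)-one (trans-decalin; C2 hydroxyl axial and syn to the C10 methyl), via chloro(methyl)aluminium alkoxide 9 (not isolated)
Conditions: Me2AlCl (2.5 equiv), CH2Cl2, −78 → 0 °C; aq. HCl
Reagents that add atoms: none
Why: Me2AlCl binds the aldehyde oxygen (the hindered enone holds a further equivalent), the isopropenyl CH2 (C3) attacks C2 and a hydrogen of the isopropenyl methyl passes to oxygen within the same closed array, after which methane loss gives the aluminium alkoxide and leaves C4=CH2. The closest known reaction is the Lewis-acid-promoted type 2 intramolecular carbonyl-ene cyclisation of 5-methylenealkanals to 3-methylenecyclohexanols. Ring A (six-membered) closes through a chair, exo with respect to the C=O and endo with respect to the C=C, and because both reacting arms are trans and equatorial on ring B only the trans-fused decalin can result. The new stereocentre C2 is controlled by the closed transition state: hydrogen transfer requires oxygen above the C4 methyl, that is axial on the forming chair and syn to the C10 methyl, so the axial carbinol is expected. The step needs chemoselectivity for the aldehyde over the ketone and proton loss from the methyl group only; the first is secured by the much lower electrophilicity of the conjugated, doubly flanked C9 ketone and the second by the intramolecular hydrogen transfer to oxygen. Should some equatorial C2 epimer arise through a boat-like closure, it is the very alcohol made in step 6 and converges there.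

Step 6
Reactants: 10 axial alcohol
Product: 12 (4aR,7R,8aR)-7-hydroxy-2,8a-dimethyl-5-methylidene-4a,5,6,7,8,8a-hexahydronaphthalen-1(4H)-one (C2 hydroxyl equatorial and anti to the C10 methyl), via equatorial 4-nitrobenzoate 11 (not isolated)
Conditions: PPh3, DIAD, 4-O2NC6H4CO2H, THF, 0 °C → rt; then K2CO3 (cat.), MeOH, rt
Reagents that add atoms: 4-nitrobenzoic acid OC(=O)c1ccc(cc1)[N+](=O)[O-]
Why: Mitsunobu esterification displaces the axial alkoxyphosphonium by SN2 from the open equatorial direction with inversion at C2, and methanolysis of the crude ester frees the equatorial alcohol, whose oxygen now stems from the acid.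

Step 7
Reactants: 12 equatorial alcohol
Product: 13 tert-butyldimethylsilyl ether of 12
Conditions: TBSCl, imidazole, DMF, rt
Reagents that add atoms: tert-butyldimethylsilyl chloride CC(C)(C)[Si](C)(C)Cl
Why: Silyl ether formation on the unhindered equatorial secondary alcohol removes the only acidic proton before the hydride, ylide and organolithium steps.

Step 8
Reactants: 13 silyl ether
Product: 15 (4aR,7R,8aR)-7-(tert-butyldimethylsilyloxy)-2,5,5,8a-tetramethyl-4a,5,6,7,8,8a-hexahydronaphthalen-1(4H)-one, via C4 sulfonyl hydrazide adduct 14 (not isolated)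
Conditions: CH2O (aq.), n-C8H17SO2NHNH2, THF; Fe(acac)3 (cat.), PhSiH3, MeOH, rt; then 60 °C
Reagents that add atoms: formaldehyde C=O
Why: Iron-hydride hydrogen-atom transfer (Mukaiyama-type radical hydrofunctionalisation, here hydromethylation) puts hydrogen on the exocyclic CH2 of the electron-rich 1,1-disubstituted alkene, the tertiary C4 radical adds to the formaldehyde sulfonylhydrazone formed in situ, and the adduct loses sulfinate and N2 on warming to leave the C4 gem-dimethyl group, while the electron-poor trisubstituted enone alkene should react much more slowly.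

Step 9
Reactants: 15 gem-dimethyl enone
Product: 16 C9-methylidene 7,9(11)-diene silyl ether
Conditions: Ph3PCH3Br, KOtBu, toluene, 90 °C
Reagents that add atoms: methyltriphenylphosphonium bromide C[P+](c1ccccc1)(c1ccccc1)c1ccccc1.[Br-]
Why: Wittig methylenation with excess ylide at elevated temperature is the established way to convert a hindered ketone that cannot enolise toward the quaternary carbon into its exocyclic alkene.

Step 10
Reactants: 16 diene
Product: 18 C11 primary alcohol with C9–H anti and CH2OH syn to the C10 methyl, via B-alkyl-9-BBN adduct 17 (not isolated)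
Conditions: 9-BBN, THF, rt → 50 °C; NaOH, H2O2, 0 °C → rt
Reagents that add atoms: hydrogen peroxide OO
Why: Hydroboration–oxidation with the bulky 9-BBN engages only the terminal carbon of the exocyclic alkene and approaches anti to the axial C10 methyl, so hydrogen is delivered to C9 trans to that methyl and the CH2OH arm ends equatorial and cis to it, as in the target.

Step 11
Reactants: 18 primary alcohol
Product: 19 C11 primary iodide
Conditions: I2, PPh3, imidazole, CH2Cl2, 0 °C → rt
Reagents that add atoms: iodine II
Why: Appel-type iodination replaces the primary hydroxyl by SN2 at CH2 without touching the stereocentres, the alkene or the silyl ether.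

Step 12
Reactants: 19 primary iodide
Product: 22 C12 pinacol boronic ester (B–C12H2–C11H2–C9), via C11 alkyllithium 20 (not isolated), via lithium chloromethylboronate complex 21 (not isolated)
Conditions: tBuLi (2.1 equiv), Et2O/pentane, −78 °C; ClCH2Bpin, −78 °C → rt
Reagents that add atoms: 2-(chloromethyl)-4,4,5,5-tetramethyl-1,3,2-dioxaborolane ClCB1OC(C)(C)C(C)(C)O1
Why: Lithium–iodine exchange followed by capture with the chloromethylboronic ester gives an ate complex whose 1,2-metallate shift expels chloride (Matteson-type homologation), inserting C12 and delivering the primary boronic ester.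

Step 13
Reactants: 23 (R)-but-3-en-2-ol
Product: 24 (R)-but-3-en-2-yl N,N-diisopropylcarbamate
Conditions: iPr2NCOCl, Et3N, DMAP (cat.), CH2Cl2, reflux
Reagents that add atoms: N,N-diisopropylcarbamoyl chloride CC(C)N(C(C)C)C(=O)Cl
Why: O-Carbamoylation (acylation at oxygen, stereocentre untouched) installs the group that directs lithiation and later acts as the leaving group.

Step 14
Reactants: 24 allylic carbamate, 22 C12 boronic ester
Product: 28 (13S) tertiary allylic alcohol bearing the C2 silyl ether, via lithiated carbamate 25 (not isolated), via lithium boronate complex 26 (not isolated), via tertiary allylic boronic ester 27 (not isolated)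
Conditions: 24, sBuLi, TMEDA, Et2O, −78 °C; 22, −78 °C → rt; NaOH, H2O2, THF, 0 °C
Reagents that add atoms: hydrogen peroxide OO
Why: In this lithiation–borylation of a secondary allylic carbamate, deprotonation and borylation at the carbamate carbon both proceed with retention, the C12 group then migrates from boron to carbon with inversion as the carbamate leaves, and oxidation of the C–B bond with retention gives the alcohol in which the chain has replaced the original hydrogen with retention, that is (13S) from the (R)-alcohol.

Step 15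
Reactants: 28 silyl ether
Product: 29 (13S)-labda-7,14-diene-2,13-diol of the target series (C2 hydroxyl equatorial)
Conditions: Bu4NF, THF, rt
Reagents that add atoms: none
Why: Fluoride-mediated desilylation frees the C2 hydroxyl while the tertiary allylic alcohol and both alkenes are inert.

Step 16
Reactants: 29 diol, 30 3-methylbut-2-enoyl chloride
Product: 31 CNP0252389.1
Conditions: 30, pyridine, DMAP (cat.), CH2Cl2, 0 °C
Reagents that add atoms: none
Why: Nucleophile-catalysed acylation is selective for the unhindered equatorial secondary alcohol over the tertiary allylic C13 alcohol, and the weak base avoids deconjugation of the senecioyl group through a vinylketene.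

**Compound list**

1 | (S)-(+)-carvone | CC1=CC[C@@H](CC1=O)C(C)=C | starting material
2 | carvone lithium dienolate (O–Li on C1, C1=C6 and C2=C3) | CC1=CC[C@@H](C=C1O[Li])C(C)=C | intermediate
3 | (5S)-2,6-dimethyl-5-(prop-1-en-2-yl)cyclohex-2-en-1-one (6-methylcarvone, C6 epimers) | CC1=CC[C@@H](C(C)C1=O)C(C)=C | intermediate
4 | ethyl bromoacetate | CCOC(=O)CBr | starting material
5 | 6-methylcarvone lithium dienolate | CC1=CC[C@@H](C(C)=C1O[Li])C(C)=C | intermediate
6 | ethyl 2-[(1R,6R)-1,3-dimethyl-2-oxo-6-(prop-1-en-2-yl)cyclohex-3-en-1-yl]acetate (CH2CO2Et trans to isopropenyl) | O=C1C(C)=CC[C@H](C(C)=C)[C@@]1(C)CC(=O)OCC | intermediate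
7 | (5R,6R)-6-(2-hydroxyethyl)-2,6-dimethyl-5-(prop-1-en-2-yl)cyclohex-2-en-1-ol (carbinol epimers) | OC1C(C)=CC[C@H](C(C)=C)[C@@]1(C)CCO | intermediate
8 | 2-[(1R,6R)-1,3-dimethyl-2-oxo-6-(prop-1-en-2-yl)cyclohex-3-en-1-yl]acetaldehyde (ene precursor) | O=C1C(C)=CC[C@H](C(C)=C)[C@@]1(C)CC=O | intermediate
9 | chloro(methyl)aluminium alkoxide of 10 | O=C1C(C)=CC[C@@H]2C(=C)C[C@H](O[Al](C)Cl)C[C@@]12C | intermediate
10 | (4aR,7S,8aR)-7-hydroxy-2,8a-dimethyl-5-methylidene-4a,5,6,7,8,8a-hexahydronaphthalen-1(4H)-one (C2–OH axial, syn to C10–CH3) | O=C1C(C)=CC[C@@H]2C(=C)C[C@H](O)C[C@@]12C | intermediate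
11 | 4-nitrobenzoate of 12 (C2 ester equatorial) | O=C1C(C)=CC[C@@H]2C(=C)C[C@@H](OC(=O)c3ccc(cc3)[N+](=O)[O-])C[C@@]12C | intermediate
12 | (4aR,7R,8aR)-7-hydroxy-2,8a-dimethyl-5-methylidene-4a,5,6,7,8,8a-hexahydronaphthalen-1(4H)-one (C2–OH equatorial, anti to C10–CH3) | O=C1C(C)=CC[C@@H]2C(=C)C[C@@H](O)C[C@@]12C | intermediate
13 | tert-butyldimethylsilyl ether of 12 | O=C1C(C)=CC[C@@H]2C(=C)C[C@@H](O[Si](C)(C)C(C)(C)C)C[C@@]12C | intermediate
14 | 13 carrying CH3 and CH2NHNHSO2(n-C8H17) on C4 (C4 epimers) | O=C1C(C)=CC[C@@H]2C(C)(CNNS(=O)(=O)CCCCCCCC)C[C@@H](O[Si](C)(C)C(C)(C)C)C[C@@]12C | intermediate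
15 | (4aR,7R,8aR)-7-(tert-butyldimethylsilyloxy)-2,5,5,8a-tetramethyl-4a,5,6,7,8,8a-hexahydronaphthalen-1(4H)-one | O=C1C(C)=CC[C@@H]2C(C)(C)C[C@@H](O[Si](C)(C)C(C)(C)C)C[C@@]12C | intermediate
16 | C9-methylidene analogue of 15 (drima-7,9(11)-diene skeleton, C2–OTBS anti to C10–CH3) | C=C1C(C)=CC[C@@H]2C(C)(C)C[C@@H](O[Si](C)(C)C(C)(C)C)C[C@@]12C | intermediate
17 | B-(C11-alkyl)-9-borabicyclo[3.3.1]nonane from 16 (C9–H anti to C10–CH3) | C1CCC2CCCC1B2C[C@@H]3C(C)=CC[C@@H]4C(C)(C)C[C@@H](O[Si](C)(C)C(C)(C)C)C[C@@]34C | intermediate
18 | 2-(tert-butyldimethylsilyloxy)drim-7-en-11-ol of the target series (C9–H anti, CH2OH syn to C10–CH3) | OC[C@@H]1C(C)=CC[C@@H]2C(C)(C)C[C@@H](O[Si](C)(C)C(C)(C)C)C[C@@]12C | intermediate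
19 | 11-iodide corresponding to 18 | IC[C@@H]1C(C)=CC[C@@H]2C(C)(C)C[C@@H](O[Si](C)(C)C(C)(C)C)C[C@@]12C | intermediate
20 | 11-lithio compound from 19 | [Li]C[C@@H]1C(C)=CC[C@@H]2C(C)(C)C[C@@H](O[Si](C)(C)C(C)(C)C)C[C@@]12C | intermediate
21 | lithium (chloromethyl)(C11-alkyl)pinacolboronate complex | [Li+].ClC[B-]1(C[C@@H]2C(C)=CC[C@@H]3C(C)(C)C[C@@H](O[Si](C)(C)C(C)(C)C)C[C@@]23C)OC(C)(C)C(C)(C)O1 | intermediate
22 | C12 pinacol boronic ester (pinB–C12H2–C11H2–C9) | CC1(C)OB(CC[C@@H]2C(C)=CC[C@@H]3C(C)(C)C[C@@H](O[Si](C)(C)C(C)(C)C)C[C@@]23C)OC1(C)C | intermediate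
23 | (R)-but-3-en-2-ol | C=C[C@@H](C)O | starting material
24 | (R)-but-3-en-2-yl N,N-diisopropylcarbamate | C=C[C@@H](C)OC(=O)N(C(C)C)C(C)C | intermediate
25 | carbamate 24 lithiated at the carbinol carbon (retention) | C=C[C@@]([Li])(C)OC(=O)N(C(C)C)C(C)C | intermediate
26 | lithium boronate complex from 25 and 22 | [Li+].C=C[C@@]([B-]3(CC[C@@H]1C(C)=CC[C@@H]2C(C)(C)C[C@@H](O[Si](C)(C)C(C)(C)C)C[C@@]12C)OC(C)(C)C(C)(C)O3)(C)OC(=O)N(C(C)C)C(C)C | intermediate
27 | tertiary allylic pinacol boronic ester at C13 | C=C[C@](B3OC(C)(C)C(C)(C)O3)(C)CC[C@@H]1C(C)=CC[C@@H]2C(C)(C)C[C@@H](O[Si](C)(C)C(C)(C)C)C[C@@]12C | intermediate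
28 | (13S)-2-(tert-butyldimethylsilyloxy)labda-7,14-dien-13-ol of the target series | C=C[C@@](C)(O)CC[C@@H]1C(C)=CC[C@@H]2C(C)(C)C[C@@H](O[Si](C)(C)C(C)(C)C)C[C@@]12C | intermediate
29 | (13S)-labda-7,14-diene-2,13-diol of the target series (C2–OH equatorial) | C=C[C@@](C)(O)CC[C@@H]1C(C)=CC[C@@H]2C(C)(C)C[C@@H](O)C[C@@]12C | intermediate
30 | 3-methylbut-2-enoyl chloride (senecioyl chloride) | CC(C)=CC(=O)Cl | starting material
31 | CNP0252389.1, (2R,5R,9R,10R,13S)-2-(3-methylbut-2-enoyloxy)labda-7,14-dien-13-ol | C=C[C@@](C)(O)CC[C@@H]1C(C)=CC[C@@H]2C(C)(C)C[C@@H](OC(=O)C=C(C)C)C[C@@]12C | target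

**Step count and risks**

Total: 16 steps. Longest linear sequence: 15 steps (steps 1–12 and 14–16 from (S)-carvone); step 13 prepares the carbamate branch.

Risk 1, step 14. The lithiated allylic carbamate may lose configuration before it is captured, or the boronic ester may be attacked through the unsubstituted far terminus of the allyl system; either would erode C13 or give a primary allylic boronate. The fallback sets out from iodide 19 and returns at alcohol 28, fixing C13 by reagent control instead. Alkylation of lithiated 1-(trimethylsilyl)propyne (nBuLi, THF, DMPU) with 19 should give the silyl alkyne F1, and K2CO3 in MeOH the terminal alkyne F2. Zirconium-catalysed carboalumination (Me3Al, Cp2ZrCl2 cat.) with trapping of the vinylalane by paraformaldehyde should give the (E)-allylic alcohol F3. Sharpless asymmetric epoxidation (Ti(OiPr)4, L-(+)-diethyl tartrate, tBuOOH) should give the (13S,14S)-epoxy alcohol F4. PPh3, I2 and imidazole should give the epoxy iodide F5, and Zn in EtOH should open it reductively to the tertiary allylic alcohol 28 with the C13–O bond untouched.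

Risk 2, step 6. The axial alkoxyphosphonium has an anti-periplanar allylic hydrogen on C3, so elimination to a diene may outrun substitution, or the hindered axial hydroxyl may not be activated at all. The fallback sets out from keto ester 6 and returns at alcohol 12, closing the same C2–C3 bond through an open transition state so that no inversion is needed. Ene-type allylic chlorination of the isopropenyl group (Ca(OCl)2, solid CO2, CH2Cl2/H2O) should give the allylic chloride F6, and silylation with Me3SiSiMe3 and Pd(dba)2 (cat.) the allylsilane F7. LiAlH4 should give the diol F8 and Swern oxidation the keto aldehyde F9. BF3·OEt2 in CH2Cl2 at −78 °C should then effect an intramolecular Hosomi–Sakurai cyclisation in which the complexed oxygen is free to take the equatorial position away from the C10 methyl and silicon loss leaves C4=CH2, giving 12 directly.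

Risk 3, step 8. Hydrogen-atom transfer to the enone alkene, or addition of the C4 radical to the enone of a second molecule, may compete with capture by the hydrazone. The fallback sets out from silyl ether 13 and returns at enone 15 without radical intermediates. Simmons–Smith cyclopropanation (Et2Zn, CH2I2) of the exocyclic alkene should give the spirocyclopropane F10, the enone alkene being inert. Hydrogenolysis of the distal cyclopropane bond (H2, PtO2, AcOH), which also saturates C7=C8, should give the gem-dimethyl ketone F11. Enolisation toward C8, the only possible direction (LiN(iPr)2, Me3SiCl), should give the silyl enol ether F12, and Saegusa–Ito oxidation (Pd(OAc)2, MeCN) should restore the C7=C8 enone 15.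

**Further compounds**

F1 | step 14 | trimethylsilyl alkyne (C11–C12H2–C13≡C14–SiMe3) from 19 | C[Si](C)(C)C#CCC[C@@H]1C(C)=CC[C@@H]2C(C)(C)C[C@@H](O[Si](C)(C)C(C)(C)C)C[C@@]12C
F2 | step 14 | terminal alkyne (C11–C12H2–C13≡C14H) | C#CCC[C@@H]1C(C)=CC[C@@H]2C(C)(C)C[C@@H](O[Si](C)(C)C(C)(C)C)C[C@@]12C
F3 | step 14 | (E)-allylic alcohol (C12H2–C13(CH3)=C14H–C15H2OH) | OC/C=C(\C)CC[C@@H]1C(C)=CC[C@@H]2C(C)(C)C[C@@H](O[Si](C)(C)C(C)(C)C)C[C@@]12C
F4 | step 14 | (13S,14S)-13,14-epoxy-15-ol | OC[C@@H]1O[C@@]1(C)CC[C@@H]2C(C)=CC[C@@H]3C(C)(C)C[C@@H](O[Si](C)(C)C(C)(C)C)C[C@@]23C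
F5 | step 14 | 15-iodide of F4 | IC[C@@H]1O[C@@]1(C)CC[C@@H]2C(C)=CC[C@@H]3C(C)(C)C[C@@H](O[Si](C)(C)C(C)(C)C)C[C@@]23C
F6 | step 6 | keto ester 6 chlorinated on the isopropenyl methyl | O=C1C(C)=CC[C@H](C(CCl)=C)[C@@]1(C)CC(=O)OCC
F7 | step 6 | keto ester 6 carrying CH2SiMe3 in place of the isopropenyl methyl (allylsilane) | O=C1C(C)=CC[C@H](C(C[Si](C)(C)C)=C)[C@@]1(C)CC(=O)OCC
F8 | step 6 | allylsilane diol (carbinol epimers) | OC1C(C)=CC[C@H](C(C[Si](C)(C)C)=C)[C@@]1(C)CCO
F9 | step 6 | allylsilane keto aldehyde | O=C1C(C)=CC[C@H](C(C[Si](C)(C)C)=C)[C@@]1(C)CC=O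
F10 | step 8 | C4 spirocyclopropane of 13 | O=C1C(C)=CC[C@@H]2C3(CC3)C[C@@H](O[Si](C)(C)C(C)(C)C)C[C@@]12C
F11 | step 8 | 7,8-dihydro derivative of 15 (C8 epimers) | O=C1C(C)CC[C@@H]2C(C)(C)C[C@@H](O[Si](C)(C)C(C)(C)C)C[C@@]12C
F12 | step 8 | trimethylsilyl enol ether of F11 (C8=C9) | C[Si](C)(C)OC1=C(C)CC[C@@H]2C(C)(C)C[C@@H](O[Si](C)(C)C(C)(C)C)C[C@@]12C
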